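## Strategy

- Retrosynthesis cuts ring C of irigenin at O1–C8a and C4–C4a, then removes the three phenol protecting groups.
- This is possible because ring C is fused to ring A through C4a–C8a, with O1 on C8a, the C4 carbonyl on C4a and the C5 oxygen next to C4a. Ring A can therefore enter as a 3-alkoxyaryne (C4a≡C8a), and O1–C2=C3(ring B)–C4 as the enolate of an α-formyl arylacetate.
- Ring A is bought as 2-methoxyresorcinol and converted into a 2-silylaryl triflate (MOM protection, C–H borylation/oxidation, bromination, retro-Brook/triflation).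
- Ring B is bought as 3-hydroxy-4,5-dimethoxybenzaldehyde, benzylated and homologated with ethyl diazoacetate to the 3-hydroxy-2-arylacrylate.
- Ring C is formed last, in the aryne annulation that joins the two fragments; the benzyl and MOM groups are then removed.
- The target has no stereocentre. The only geometric element is the Z enol(ate) of the acrylate (oxygen cis to the ester), held by hydrogen bond or metal chelate and erased when ring C becomes aromatic.

Key step: step 7

Assumption: 2-methoxyresorcinol, 3-hydroxy-4,5-dimethoxybenzaldehyde and ethyl diazoacetate are taken as purchasable. Positions are given in isoflavone numbering (O1, C2, C3, C4, C4a, C5–C8, C8a; primed numbers for ring B).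

## Route

Step 1
Reactants: 1 2-methoxyresorcinol (2-methoxybenzene-1,3-diol)
Product: 2 2-methoxy-1,3-bis(methoxymethoxy)benzene
Conditions: MOMCl (2.6 equiv), iPr2NEt (3.5 equiv), CH2Cl2, 0 °C to rt
Reagents that add atoms: chloromethyl methyl ether, COCCl
Why: Double Williamson-type O-alkylation of the two phenols with the α-chloro ether should be clean, and the MOM acetals resist the bases, organolithium and fluoride used later yet leave with mild acid at the end.

Step 2
Reactants: 2 2-methoxy-1,3-bis(methoxymethoxy)benzene
Product: 4 4-methoxy-3,5-bis(methoxymethoxy)phenol, via aryl pinacol boronate 3 (not isolated)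
Conditions: B2pin2 (0.6 equiv), [Ir(OMe)(cod)]2 (1.5 mol%), 4,4'-di-tert-butyl-2,2'-bipyridine (3 mol%), THF, 80 °C; then 30% H2O2, aq. NaOH, 0 °C to rt
Reagents that add atoms: hydrogen peroxide, OO
Why: Sterically governed iridium-catalysed aromatic C–H borylation should occur only at the one ring CH without an ortho substituent, and basic peroxide oxidation of the C–B bond (1,2-aryl shift from boron to oxygen) then gives the symmetrical phenol in the same flask.

Step 3
Reactants: 4 4-methoxy-3,5-bis(methoxymethoxy)phenol
Product: 5 2-bromo-4-methoxy-3,5-bis(methoxymethoxy)phenol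
Conditions: NBS (1.0 equiv), iPr2NH (10 mol%), CH2Cl2, −78 °C
Reagents that add atoms: N-bromosuccinimide, O=C1CCC(=O)N1Br
Why: Electrophilic aromatic bromination ortho to the free hydroxyl; the two open positions are equivalent by symmetry, so only mono- versus dibromination must be controlled, which one equivalent of NBS at low temperature should do, and the neutral succinimide by-product spares the MOM acetals.

Step 4
Reactants: 5 2-bromo-4-methoxy-3,5-bis(methoxymethoxy)phenol
Product: 9 4-methoxy-3,5-bis(methoxymethoxy)-2-(trimethylsilyl)phenyl trifluoromethanesulfonate, via aryl trimethylsilyl ether 6 (not isolated), via aryllithium 7 (not isolated), via lithium silylphenoxide 8 (not isolated)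
Conditions: (Me3Si)2NH, THF, 65 °C, then evaporation; n-BuLi (1.1 equiv), THF, −78 °C; Tf2O (1.2 equiv), −78 °C
Reagents that add atoms: hexamethyldisilazane, C[Si](C)(C)N[Si](C)(C)C; trifluoromethanesulfonic anhydride, O=S(=O)(OS(=O)(=O)C(F)(F)F)C(F)(F)F
Why: O-silylation, bromine–lithium exchange, 1,3 O-to-C silyl shift (retro-Brook rearrangement) driven by formation of the phenoxide, and O-triflation form the standard one-pot route from 2-bromophenols to 2-(trimethylsilyl)aryl triflates; the exchange at −78 °C should outrun any MOM-directed deprotonation.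

Step 5
Reactants: 10 3-hydroxy-4,5-dimethoxybenzaldehyde
Product: 11 3-benzyloxy-4,5-dimethoxybenzaldehyde
Conditions: BnBr, K2CO3, DMF, rt
Reagents that add atoms: benzyl bromide, BrCc1ccccc1
Why: Williamson ether synthesis on the phenoxide; the benzyl ether survives the strong acid of the next step and the fluoride and enolate of the annulation, which an acetal protecting group might not.

Step 6
Reactants: 11 3-benzyloxy-4,5-dimethoxybenzaldehyde; 12 ethyl diazoacetate
Product: 13 ethyl (Z)-2-(3-benzyloxy-4,5-dimethoxyphenyl)-3-hydroxyacrylate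
Conditions: HBF4·OEt2 (10 mol%), CH2Cl2, −78 °C, slow addition of 12
Reagents that add atoms: none
Why: Brønsted-acid-catalysed addition of the diazo ester to the aldehyde, then loss of N2 with 1,2-shift of the electron-rich aryl group (a known route from aryl aldehydes to 3-hydroxy-2-arylacrylates), places the aldehyde carbon at the future C2, the diazo carbon at C3 and the ester carbon at C4; the Z enol is the hydrogen-bonded, stable tautomer.

Step 7
Reactants: 9 4-methoxy-3,5-bis(methoxymethoxy)-2-(trimethylsilyl)phenyl trifluoromethanesulfonate; 13 ethyl (Z)-2-(3-benzyloxy-4,5-dimethoxyphenyl)-3-hydroxyacrylate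
Product: 17 3-(3-benzyloxy-4,5-dimethoxyphenyl)-6-methoxy-5,7-bis(methoxymethoxy)-4H-chromen-4-one, via sodium enolate 14 (not isolated), via aryne 15 (not isolated), via aryl anion 16 (not isolated)
Conditions: 13 (1.2 equiv), NaH (1.2 equiv), THF, 0 °C to rt; then 9 (1.0 equiv), CsF (3 equiv), THF, 65 °C
Reagents that add atoms: none
Why: Proposed new method: CsF desilylates 9 and triflate departs to give the 3-alkoxyaryne 15, the formyl-derived oxygen of enolate 14 adds to the aryne carbon that becomes C8a (bond O1–C8a), and the aryl anion 16 thereby generated at C4a attacks the ester carbonyl and expels ethoxide (bond C4–C4a). The closest known reaction type is the CsF-mediated annulation of arynes with salicylate esters to xanthones (phenoxide O-arylation, then intramolecular acyl substitution by the aryl anion), here with an enol in place of the phenol; aryne insertion into carboxylic acid C–O bonds is a second relative. Ring C, the only ring formed, closes by 6-exo-trig attack of C4a on the ester carbon. No stereocentre is created; the one geometric requirement, enol oxygen cis to the ester, should be met by the sodium chelate of 14 in THF and disappears in the aromatic pyranone. The step needs O- rather than C-arylation, expected because the alpha carbon is fully substituted and aryl-shielded and such enolates take hard electrophiles at oxygen, and a single orientation on the aryne, secured by the inductively withdrawing C5 OMOM group, which makes the remote carbon (C8a) the electrophilic one and places the anion beside it at C4a. Preforming the enolate with NaH removes every proton source, so 16 should have no outlet other than cyclisation.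

Step 8
Reactants: 17 3-(3-benzyloxy-4,5-dimethoxyphenyl)-6-methoxy-5,7-bis(methoxymethoxy)-4H-chromen-4-one
Product: 18 3-(3-hydroxy-4,5-dimethoxyphenyl)-6-methoxy-5,7-bis(methoxymethoxy)-4H-chromen-4-one
Conditions: H2 (1 atm), 10% Pd/C, EtOAc–MeOH, rt, stopped after one equivalent of H2
Reagents that add atoms: none
Why: Catalytic hydrogenolysis of the benzyl aryl ether is much faster than saturation of the C2–C3 bond of an isoflavone, so stopping at one equivalent of hydrogen should free the 3'-hydroxyl while the MOM acetals and the pyranone stay intact.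

Step 9
Reactants: 18 3-(3-hydroxy-4,5-dimethoxyphenyl)-6-methoxy-5,7-bis(methoxymethoxy)-4H-chromen-4-one
Product: 19 irigenin (5,7-dihydroxy-3-(3-hydroxy-4,5-dimethoxyphenyl)-6-methoxy-4H-chromen-4-one)
Conditions: HCl (1 M, methanolic), MeOH–THF, 45 °C
Reagents that add atoms: none
Why: Acid-catalysed acetal exchange with methanol (transacetalisation to dimethoxymethane) should remove both MOM groups, while the aryl methyl ethers and the isoflavone core are stable to dilute methanolic HCl.

## Compound list

1 | 2-methoxyresorcinol | COc1c(O)cccc1O | starting material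
2 | 2-methoxy-1,3-bis(methoxymethoxy)benzene | COCOc1cccc(OCOC)c1OC | intermediate
3 | 2-[4-methoxy-3,5-bis(methoxymethoxy)phenyl]-4,4,5,5-tetramethyl-1,3,2-dioxaborolane | COCOc1cc(B2OC(C)(C)C(C)(C)O2)cc(OCOC)c1OC | intermediate
4 | 4-methoxy-3,5-bis(methoxymethoxy)phenol | COCOc1cc(O)cc(OCOC)c1OC | intermediate
5 | 2-bromo-4-methoxy-3,5-bis(methoxymethoxy)phenol | COCOc1cc(O)c(Br)c(OCOC)c1OC | intermediate
6 | [2-bromo-4-methoxy-3,5-bis(methoxymethoxy)phenoxy]trimethylsilane | COCOc1cc(O[Si](C)(C)C)c(Br)c(OCOC)c1OC | intermediate
7 | [2-lithio-4-methoxy-3,5-bis(methoxymethoxy)phenoxy]trimethylsilane | COCOc1cc(O[Si](C)(C)C)c([Li])c(OCOC)c1OC | intermediate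
8 | lithium 4-methoxy-3,5-bis(methoxymethoxy)-2-(trimethylsilyl)phenoxide | [Li+].[O-]c1cc(OCOC)c(OC)c(OCOC)c1[Si](C)(C)C | intermediate
9 | 4-methoxy-3,5-bis(methoxymethoxy)-2-(trimethylsilyl)phenyl trifluoromethanesulfonate | COCOc1cc(OS(=O)(=O)C(F)(F)F)c([Si](C)(C)C)c(OCOC)c1OC | intermediate
10 | 3-hydroxy-4,5-dimethoxybenzaldehyde | COc1cc(C=O)cc(O)c1OC | starting material
11 | 3-benzyloxy-4,5-dimethoxybenzaldehyde | COc1cc(C=O)cc(OCc2ccccc2)c1OC | intermediate
12 | ethyl diazoacetate | CCOC(=O)C=[N+]=[N-] | starting material
13 | ethyl (Z)-2-(3-benzyloxy-4,5-dimethoxyphenyl)-3-hydroxyacrylate | O/C=C(\C(=O)OCC)c1cc(OCc2ccccc2)c(OC)c(OC)c1 | intermediate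
14 | sodium (Z)-2-(3-benzyloxy-4,5-dimethoxyphenyl)-3-ethoxy-3-oxoprop-1-en-1-olate | [Na+].[O-]/C=C(\C(=O)OCC)c1cc(OCc2ccccc2)c(OC)c(OC)c1 | intermediate
15 | 4-methoxy-3,5-bis(methoxymethoxy)benzyne (1,2-didehydrobenzene) | COCOC1=CC#CC(OCOC)=C1OC | intermediate
16 | sodium salt of the C4a carbanion of ethyl (Z)-2-(3-benzyloxy-4,5-dimethoxyphenyl)-3-[4-methoxy-3,5-bis(methoxymethoxy)phenoxy]acrylate | [Na+].[c-]1c(OCOC)c(OC)c(OCOC)cc1O/C=C(\C(=O)OCC)c1cc(OCc2ccccc2)c(OC)c(OC)c1 | intermediate
17 | 3-(3-benzyloxy-4,5-dimethoxyphenyl)-6-methoxy-5,7-bis(methoxymethoxy)-4H-chromen-4-one | COCOc1cc2occ(-c3cc(OC)c(OC)c(OCc4ccccc4)c3)c(=O)c2c(OCOC)c1OC | intermediate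
18 | 3-(3-hydroxy-4,5-dimethoxyphenyl)-6-methoxy-5,7-bis(methoxymethoxy)-4H-chromen-4-one | COCOc1cc2occ(-c3cc(OC)c(OC)c(O)c3)c(=O)c2c(OCOC)c1OC | intermediate
19 | irigenin | COc1cc(-c2coc3cc(O)c(OC)c(O)c3c2=O)cc(O)c1OC | target

## Summary and risks

Total step count: 9. Longest linear sequence: 7 steps (steps 1–4, then 7–9, from 2-methoxyresorcinol).

Steps most likely to fail:

**Step 7.** The ambident enolate may be arylated at carbon, after which the aryl anion transfers the formyl group instead of closing ring C. O-arylation may also occur from the extended enolate geometry, in which the aryl anion cannot reach the ester, or the liberated ethoxide may consume aryne or attack C2 of the product. The fallback builds the isoflavone by the known 3-iodochromone/Suzuki–Miyaura sequence, so that the C3–C1' bond is made by cross-coupling on a preformed chromone. It sets out from bromophenol 5 (with purchased 2,3-dimethoxyphenol for ring B) and comes back to the route at irigenin 19.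
- Ring A/C: treatment of 5 with n-BuLi (2.2 equiv, THF, −78 °C) and N-methoxy-N-methylacetamide should give 1-[2-hydroxy-5-methoxy-4,6-bis(methoxymethoxy)phenyl]ethan-1-one F1. Condensation with N,N-dimethylformamide dimethyl acetal (toluene, 90 °C) should give (E)-3-(dimethylamino)-1-[2-hydroxy-5-methoxy-4,6-bis(methoxymethoxy)phenyl]prop-2-en-1-one F2. Iodine with pyridine in CHCl3 at rt should then close ring C to 3-iodo-6-methoxy-5,7-bis(methoxymethoxy)-4H-chromen-4-one F3.
- Ring B: 2,3-dimethoxyphenol with MOMCl and iPr2NEt should give 1,2-dimethoxy-3-(methoxymethoxy)benzene F4. Iridium-catalysed C–H borylation as in step 2 (B2pin2, [Ir(OMe)(cod)]2, 4,4'-di-tert-butyl-2,2'-bipyridine) should give 2-[3,4-dimethoxy-5-(methoxymethoxy)phenyl]-4,4,5,5-tetramethyl-1,3,2-dioxaborolane F5.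
- Union and release: Suzuki–Miyaura coupling of F3 with F5 (Pd(PPh3)4, a zerovalent palladium catalyst, aq. Na2CO3, dioxane, 80 °C) should give 3-[3,4-dimethoxy-5-(methoxymethoxy)phenyl]-6-methoxy-5,7-bis(methoxymethoxy)-4H-chromen-4-one F6. Methanolic HCl under the conditions of step 9 should then free all three phenols to give 19.

**Step 4.** The O-to-C silyl shift may be incomplete, n-BuLi may deprotonate next to a MOM group or attack silicon, or the crowded, electron-rich aryl silane may lose silicon by protonation on work-up. Over-bromination in step 3 would add to the same problem. The fallback installs silicon by directed ortho-metalation and needs no halogen. It sets out from phenol 4 and comes back at triflate 9.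
- Carbamoylation of 4 (NaH, Et2NCOCl, THF) should give 4-methoxy-3,5-bis(methoxymethoxy)phenyl N,N-diethylcarbamate F7.
- Lithiation with s-BuLi/TMEDA in THF at −78 °C, at the position flanked by the carbamate and a MOM ether, followed by Me3SiCl should give 4-methoxy-3,5-bis(methoxymethoxy)-2-(trimethylsilyl)phenyl N,N-diethylcarbamate F8.
- Reductive removal of the carbamate with LiAlH4 (THF, 0 °C to rt) should give 4-methoxy-3,5-bis(methoxymethoxy)-2-(trimethylsilyl)phenol F9.
- Triflation (Tf2O, pyridine, CH2Cl2, 0 °C) should give 9.

**Step 6.** A 1,2-hydride shift may compete with the aryl shift and give the β-keto ester, or acid-induced decomposition of the diazo ester may outrun its addition to the aldehyde. The fallback reaches the same formyl ester by migration of the ester group instead of the aryl group. It sets out from aldehyde 11 and comes back at hydroxyacrylate 13.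
- Darzens condensation of 11 with ethyl chloroacetate (NaOEt, EtOH–THF, 0 °C) should give ethyl 3-(3-benzyloxy-4,5-dimethoxyphenyl)oxirane-2-carboxylate F10, as a cis/trans mixture in which both isomers are usable.
- BF3·OEt2 in CH2Cl2 at 0 °C should open the epoxide at the benzylic carbon and induce the known 1,2-shift of the ethoxycarbonyl group of 3-aryl glycidic esters (Meinwald-type rearrangement); the resulting α-formyl ester enolises to 13.

## Further compounds

F1 | step 7 | 1-[2-hydroxy-5-methoxy-4,6-bis(methoxymethoxy)phenyl]ethan-1-one | CC(=O)c1c(O)cc(OCOC)c(OC)c1OCOC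
F2 | step 7 | (E)-3-(dimethylamino)-1-[2-hydroxy-5-methoxy-4,6-bis(methoxymethoxy)phenyl]prop-2-en-1-one | CN(C)/C=C/C(=O)c1c(O)cc(OCOC)c(OC)c1OCOC
F3 | step 7 | 3-iodo-6-methoxy-5,7-bis(methoxymethoxy)-4H-chromen-4-one | COCOc1cc2occ(I)c(=O)c2c(OCOC)c1OC
F4 | step 7 | 1,2-dimethoxy-3-(methoxymethoxy)benzene | COCOc1cccc(OC)c1OC
F5 | step 7 | 2-[3,4-dimethoxy-5-(methoxymethoxy)phenyl]-4,4,5,5-tetramethyl-1,3,2-dioxaborolane | COCOc1cc(B2OC(C)(C)C(C)(C)O2)cc(OC)c1OC
F6 | step 7 | 3-[3,4-dimethoxy-5-(methoxymethoxy)phenyl]-6-methoxy-5,7-bis(methoxymethoxy)-4H-chromen-4-one | COCOc1cc2occ(-c3cc(OC)c(OC)c(OCOC)c3)c(=O)c2c(OCOC)c1OC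
F7 | step 4 | 4-methoxy-3,5-bis(methoxymethoxy)phenyl N,N-diethylcarbamate | CCN(CC)C(=O)Oc1cc(OCOC)c(OC)c(OCOC)c1
F8 | step 4 | 4-methoxy-3,5-bis(methoxymethoxy)-2-(trimethylsilyl)phenyl N,N-diethylcarbamate | CCN(CC)C(=O)Oc1cc(OCOC)c(OC)c(OCOC)c1[Si](C)(C)C
F9 | step 4 | 4-methoxy-3,5-bis(methoxymethoxy)-2-(trimethylsilyl)phenol | COCOc1cc(O)c([Si](C)(C)C)c(OCOC)c1OC
F10 | step 6 | ethyl 3-(3-benzyloxy-4,5-dimethoxyphenyl)oxirane-2-carboxylate (cis/trans mixture, racemic) | CCOC(=O)C1OC1c1cc(OCc2ccccc2)c(OC)c(OC)c1
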